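## Retrosynthetic overview

1. The strategy rests on the 5-hydroxyindole: its oxygen on C5 sits para to the nitrogen-bearing C7a on the benzo ring C3a–C4–C5–C6–C7–C7a, which is the oxygen pattern of 1,4-benzoquinone. Cutting C3–C3a and N1–C7a (Nenitzescu) gives benzoquinone and the N-benzyl enamine of an arylacetaldehyde whose aryl group is the hexasubstituted central ring already carrying the methoxyindole.
2. The enamine comes from the arylacetaldehyde and benzylamine; the aldehyde comes from an (E)-2-ethoxyvinyl arene, made by Suzuki coupling of an aryl bromide with 2-ethoxyvinylboronate.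
3. The aryl bromide comes from a mono-Suzuki coupling of 1,4-dibromo-2,3,5,6-tetramethoxybenzene (from 1,2,4,5-tetramethoxybenzene) with a 1-benzyl-5-methoxyindol-3-ylboronate (from 5-methoxyindole).
4. Ring order: the central benzene ring and the methoxyindole are bought intact; the pyrrole ring of the hydroxyindole is the only ring formed, on benzoquinone, which becomes its benzo ring. Both N-benzyl groups are removed last.

Key step: step 8

Remark on the chemistry: the condensate of the arylacetaldehyde with benzylamine is an imine–enamine tautomer pair. The two methoxy groups flanking the side chain twist the central ring out of conjugation, so the enamine is not expected to be favoured or isolable. The pair is therefore carried forward crude and counted as the enamine, the tautomer that reacts in the key step.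

## Route

Step 1
Reactants: 1 1,2,4,5-tetramethoxybenzene
Product: 2 1,4-dibromo-2,3,5,6-tetramethoxybenzene
Conditions: Br2 (2.2 equiv), CH2Cl2, 0 °C to rt
Reagents that add atoms: bromine, BrBr
Why: Electrophilic aromatic bromination: the only two ring C–H positions of 1 are each flanked by two methoxy groups and strongly activated, so double substitution gives the symmetric para-dibromide without regiochemical choice, and the anhydrous medium avoids oxidative demethylation to a quinone.

Step 2
Reactants: 3 5-methoxy-1H-indole
Product: 5 1-benzyl-3-iodo-5-methoxy-1H-indole, via 3-iodo-5-methoxy-1H-indole 4 (not isolated)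
Conditions: I2 (1.05 equiv), KOH (3 equiv), DMF, rt; then BnBr (1.2 equiv), 0 °C to rt
Reagents that add atoms: iodine, II; benzyl bromide, BrCc1ccccc1
Why: Electrophilic iodination of the indolyl anion at C3, its most nucleophilic carbon, followed by SN2 N-benzylation in the same pot, so that the light-sensitive N–H iodoindole 4 is never handled.

Step 3
Reactants: 5 1-benzyl-3-iodo-5-methoxy-1H-indole
Product: 7 1-benzyl-5-methoxy-3-(4,4,5,5-tetramethyl-1,3,2-dioxaborolan-2-yl)-1H-indole, via indol-3-ylmagnesium chloride 6 (not isolated)
Conditions: i-PrMgCl·LiCl (1.2 equiv), THF, 0 °C; then i-PrOBpin (1.5 equiv), 0 °C to rt; aq NH4Cl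
Reagents that add atoms: 2-isopropoxy-4,4,5,5-tetramethyl-1,3,2-dioxaborolane, CC(C)OB1OC(C)(C)C(C)(C)O1
Why: Iodine–magnesium exchange with the turbo-Grignard reagent gives the C3 Grignard 6 without touching C2–H or the benzylic CH2, and 6 is trapped at boron by displacement of isopropoxide (borylation of an aryl Grignard reagent).

Step 4
Reactants: 2 1,4-dibromo-2,3,5,6-tetramethoxybenzene (threefold excess); 7 1-benzyl-5-methoxy-3-(4,4,5,5-tetramethyl-1,3,2-dioxaborolan-2-yl)-1H-indole
Product: 8 1-benzyl-3-(4-bromo-2,3,5,6-tetramethoxyphenyl)-5-methoxy-1H-indole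
Conditions: Pd(OAc)2 (5 mol %), SPhos (10 mol %), K3PO4 (3 equiv), toluene/H2O, 80 °C; excess 2 recovered
Reagents that add atoms: none
Why: Suzuki–Miyaura coupling in which the bulky electron-rich biarylphosphine allows oxidative addition of zerovalent palladium into the di-ortho-methoxy C–Br bond, and the threefold excess of the symmetric dibromide keeps the coupling at one bromine.

Step 5
Reactants: 8 1-benzyl-3-(4-bromo-2,3,5,6-tetramethoxyphenyl)-5-methoxy-1H-indole; 9 (E)-2-(2-ethoxyethenyl)-4,4,5,5-tetramethyl-1,3,2-dioxaborolane
Product: 10 1-benzyl-3-{4-[(E)-2-ethoxyethenyl]-2,3,5,6-tetramethoxyphenyl}-5-methoxy-1H-indole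
Conditions: Pd(OAc)2 (5 mol %), SPhos (10 mol %), K3PO4 (3 equiv), dioxane/H2O, 90 °C
Reagents that add atoms: none
Why: Second Suzuki–Miyaura coupling at the remaining hindered C–Br bond, with retention of the E geometry of the alkenylboronate, which installs the two-carbon aldehyde equivalent.

Step 6
Reactants: 10 1-benzyl-3-{4-[(E)-2-ethoxyethenyl]-2,3,5,6-tetramethoxyphenyl}-5-methoxy-1H-indole
Product: 11 2-[4-(1-benzyl-5-methoxy-1H-indol-3-yl)-2,3,5,6-tetramethoxyphenyl]acetaldehyde
Conditions: 1 M aq HCl, THF, 40 °C, argon; crude aldehyde used at once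
Reagents that add atoms: water, O
Why: Acid-catalysed hydrolysis of an enol ether (protonation at the aryl-bearing carbon, capture of the oxocarbenium ion by water, loss of ethanol), under which the aryl methyl ethers and the N-benzylindole are stable.

Step 7
Reactants: 11 2-[4-(1-benzyl-5-methoxy-1H-indol-3-yl)-2,3,5,6-tetramethoxyphenyl]acetaldehyde; 12 benzylamine
Product: 14 (E)-N-benzyl-2-[4-(1-benzyl-5-methoxy-1H-indol-3-yl)-2,3,5,6-tetramethoxyphenyl]ethen-1-amine, via N-benzyl aldimine 13 (not isolated)
Conditions: BnNH2 (1.0 equiv), 4 Å MS, CH2Cl2, rt, argon; filtered and used at once as the crude solution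
Reagents that add atoms: none
Why: Condensation of an aldehyde with a primary amine over a drying agent gives aldimine 13, which equilibrates by 1,3-proton shift with the secondary enamine 14 (imine–enamine tautomerism), and exactly one equivalent of amine is used so that no free benzylamine reaches the quinone in step 8.

Step 8
Reactants: 14 (E)-N-benzyl-2-[4-(1-benzyl-5-methoxy-1H-indol-3-yl)-2,3,5,6-tetramethoxyphenyl]ethen-1-amine; 15 1,4-benzoquinone
Product: 18 1-benzyl-3-[4-(1-benzyl-5-methoxy-1H-indol-3-yl)-2,3,5,6-tetramethoxyphenyl]-1H-indol-5-ol, via hydroquinone adduct 16 (not isolated), via quinone adduct 17 (not isolated)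
Conditions: 15 (1.5 equiv), ZnI2 (20 mol %), CH2Cl2, 0 °C to rt, slow addition of the solution of 14, argon, dark
Reagents that add atoms: none
Why: Proposed new method: the Nenitzescu 5-hydroxyindole synthesis, known for β-aminocrotonates and other acyl-stabilised enamines with 1,4-benzoquinone under ZnI2 or ZnCl2 catalysis (the closest known reaction type), is extended here to an aldehyde-derived secondary enamine without an acyl group, on the reasoning that such an enamine is the stronger carbon nucleophile and that imines are known to add to Michael acceptors through their secondary enamine tautomers. The aryl-bearing β-carbon of 14 adds to a C–H carbon of 15 and the adduct tautomerises to hydroquinone 16 (C3–C3a bond); excess 15 oxidises 16 to quinone 17, whose enamine nitrogen attacks the neighbouring quinone carbonyl in a 5-exo-trig closure (N1–C7a bond), and loss of water followed by reduction of the quinone iminium ion by hydroquinone gives the aromatic pyrrole ring. No stereocentre is formed, and since the four C–H positions of 15 are equivalent the hydroxyl can only end on C5, para to nitrogen. The selectivity needed is closure through nitrogen and not through the hydroquinone oxygen, which would lead to a 5-hydroxybenzofuran by loss of benzylamine; the N–H of the secondary enamine, the excess of quinone that turns 16 quickly into 17 (which has no phenolic oxygen left) and zinc coordination are expected to secure it. Dichloromethane is used because nitromethane, the classical solvent, could add to the aldimine tautomer in a nitro-Mannich reaction. C2 of the indole already present is shielded by the hexasubstituted ring and should not add to the quinone under this mild Lewis acid.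

Step 9
Reactants: 18 1-benzyl-3-[4-(1-benzyl-5-methoxy-1H-indol-3-yl)-2,3,5,6-tetramethoxyphenyl]-1H-indol-5-ol
Product: 19 3-[4-(5-methoxy-1H-indol-3-yl)-2,3,5,6-tetramethoxyphenyl]-1H-indol-5-ol (CNP0244913.0)
Conditions: Na (6 equiv), NH3(l)/THF, −78 °C; solid NH4Cl; degassed work-up
Reagents that add atoms: none
Why: Dissolving-metal reductive cleavage of both N-benzyl C–N bonds: electron transfer to the benzyl group expels the indolide anion, and the phenoxide and indolide anions so formed, together with the absence of a proton source, protect the electron-rich rings from Birch reduction.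

## Compound list

1 | 1,2,4,5-tetramethoxybenzene | COc1cc(OC)c(OC)cc1OC | starting material
2 | 1,4-dibromo-2,3,5,6-tetramethoxybenzene | COc1c(Br)c(OC)c(OC)c(Br)c1OC | intermediate
3 | 5-methoxy-1H-indole | COc1ccc2[nH]ccc2c1 | starting material
4 | 3-iodo-5-methoxy-1H-indole | COc1ccc2[nH]cc(I)c2c1 | intermediate
5 | 1-benzyl-3-iodo-5-methoxy-1H-indole | COc1ccc2c(c1)c(I)cn2Cc1ccccc1 | intermediate
6 | (1-benzyl-5-methoxy-1H-indol-3-yl)magnesium chloride | COc1ccc2c(c1)c([Mg]Cl)cn2Cc1ccccc1 | intermediate
7 | 1-benzyl-5-methoxy-3-(4,4,5,5-tetramethyl-1,3,2-dioxaborolan-2-yl)-1H-indole | COc1ccc2c(c1)c(cn2Cc1ccccc1)B1OC(C)(C)C(C)(C)O1 | intermediate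
8 | 1-benzyl-3-(4-bromo-2,3,5,6-tetramethoxyphenyl)-5-methoxy-1H-indole | COc1ccc2c(c1)c(cn2Cc1ccccc1)-c1c(OC)c(OC)c(Br)c(OC)c1OC | intermediate
9 | (E)-2-(2-ethoxyethenyl)-4,4,5,5-tetramethyl-1,3,2-dioxaborolane | CCO/C=C/B1OC(C)(C)C(C)(C)O1 | starting material
10 | 1-benzyl-3-{4-[(E)-2-ethoxyethenyl]-2,3,5,6-tetramethoxyphenyl}-5-methoxy-1H-indole | CCO/C=C/c1c(OC)c(OC)c(-c2cn(Cc3ccccc3)c3ccc(OC)cc23)c(OC)c1OC | intermediate
11 | 2-[4-(1-benzyl-5-methoxy-1H-indol-3-yl)-2,3,5,6-tetramethoxyphenyl]acetaldehyde | O=CCc1c(OC)c(OC)c(-c2cn(Cc3ccccc3)c3ccc(OC)cc23)c(OC)c1OC | intermediate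
12 | benzylamine | NCc1ccccc1 | starting material
13 | (E)-N-benzyl-2-[4-(1-benzyl-5-methoxy-1H-indol-3-yl)-2,3,5,6-tetramethoxyphenyl]ethan-1-imine | COc1ccc2c(c1)c(cn2Cc1ccccc1)-c1c(OC)c(OC)c(C/C=N/Cc2ccccc2)c(OC)c1OC | intermediate
14 | (E)-N-benzyl-2-[4-(1-benzyl-5-methoxy-1H-indol-3-yl)-2,3,5,6-tetramethoxyphenyl]ethen-1-amine | COc1ccc2c(c1)c(cn2Cc1ccccc1)-c1c(OC)c(OC)c(/C=C/NCc2ccccc2)c(OC)c1OC | intermediate
15 | 1,4-benzoquinone | O=C1C=CC(=O)C=C1 | starting material
16 | 2-{2-(benzylamino)-1-[4-(1-benzyl-5-methoxy-1H-indol-3-yl)-2,3,5,6-tetramethoxyphenyl]ethenyl}benzene-1,4-diol (alkene geometry not defined) | COc1ccc2c(c1)c(cn2Cc1ccccc1)-c1c(OC)c(OC)c(C(=CNCc2ccccc2)c2cc(O)ccc2O)c(OC)c1OC | intermediate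
17 | 2-{2-(benzylamino)-1-[4-(1-benzyl-5-methoxy-1H-indol-3-yl)-2,3,5,6-tetramethoxyphenyl]ethenyl}cyclohexa-2,5-diene-1,4-dione (alkene geometry not defined) | COc1ccc2c(c1)c(cn2Cc1ccccc1)-c1c(OC)c(OC)c(C(=CNCc2ccccc2)C2=CC(=O)C=CC2=O)c(OC)c1OC | intermediate
18 | 1-benzyl-3-[4-(1-benzyl-5-methoxy-1H-indol-3-yl)-2,3,5,6-tetramethoxyphenyl]-1H-indol-5-ol | COc1ccc2c(c1)c(cn2Cc1ccccc1)-c1c(OC)c(OC)c(-c2cn(Cc3ccccc3)c3ccc(O)cc23)c(OC)c1OC | intermediate
19 | 3-[4-(5-methoxy-1H-indol-3-yl)-2,3,5,6-tetramethoxyphenyl]-1H-indol-5-ol (CNP0244913.0) | COc1ccc2[nH]cc(-c3c(OC)c(OC)c(-c4c[nH]c5ccc(O)cc45)c(OC)c3OC)c2c1 | target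

## Step count and risks

Total step count: 9. Longest linear sequence: 8 steps (steps 2 to 9, from 5-methoxyindole 3 to 19).

Steps most likely to fail:

1. Step 8 (proposed new method). The hydroquinone adduct may close through oxygen and lose benzylamine before it is oxidised. The imine tautomer or traces of free benzylamine may add to the quinone through nitrogen. The imine may also condense with itself before carbon–carbon bond formation. Fallback (Fischer indole synthesis, known chemistry), setting out from 11 and coming back at 19: aldehyde 11 would be condensed with commercial (4-benzyloxyphenyl)hydrazine hydrochloride (NaOAc, EtOH, rt) to give the 4-(benzyloxy)phenylhydrazone F1. Heating F1 with ZnCl2 in AcOH at 80 °C should bring about the [3,3]-sigmatropic shift and loss of ammonia, giving 1-benzyl-3-{4-[5-(benzyloxy)-1H-indol-3-yl]-2,3,5,6-tetramethoxyphenyl}-5-methoxy-1H-indole F2. The para substituent of the hydrazine can only end at C5 and the aryl-bearing carbon becomes C3. Sodium in liquid ammonia under the conditions of step 9 would then cleave the N-benzyl and the O-benzyl groups together to give 19.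

2. Step 9. Electron transfer may go beyond benzyl cleavage: Birch reduction of an indole ring before its nitrogen is freed, or reductive loss of a methoxy group from the crowded central ring. Cleavage of the second benzyl group may be incomplete, and the free hydroxyindole may oxidise in air during work-up. Fallback, setting out from 18 and coming back at 19: the benzyl groups would be removed as cations instead of by reduction, with AlCl3 in anisole at rt (Lewis-acid-mediated transfer of benzyl from indole nitrogen to the arene solvent). This fallback makes no new compound (F0).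

3. Step 4. Coupling may run on to the second bromine of the symmetric dibromide. Protodeboronation of the indol-3-ylboronate may outrun transmetalation at the hindered palladium centre, and oxidative addition into the electron-rich C–Br bond may be slow. Fallback (polarity reversed), setting out from 2 and 5 and coming back at 8: one bromine–lithium exchange on 2 (n-BuLi, 1.0 equiv, THF, −78 °C) would give (4-bromo-2,3,5,6-tetramethoxyphenyl)lithium F3, which fixes mono-functionalisation by stoichiometry. Transmetalation with ZnCl2 would give (4-bromo-2,3,5,6-tetramethoxyphenyl)zinc chloride F4. Negishi coupling of F4 with iodoindole 5 (Pd2(dba)3, SPhos, THF, 60 °C) should give 8, because zerovalent palladium inserts into the C–I bond of 5 well before the hindered C–Br bond. Step 3 is then not needed.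

## Further compounds

F1 | step 8 | (E)-1-[4-(benzyloxy)phenyl]-2-{2-[4-(1-benzyl-5-methoxy-1H-indol-3-yl)-2,3,5,6-tetramethoxyphenyl]ethylidene}hydrazine | COc1ccc2c(c1)c(cn2Cc1ccccc1)-c1c(OC)c(OC)c(C/C=N/Nc2ccc(OCc3ccccc3)cc2)c(OC)c1OC
F2 | step 8 | 1-benzyl-3-{4-[5-(benzyloxy)-1H-indol-3-yl]-2,3,5,6-tetramethoxyphenyl}-5-methoxy-1H-indole | COc1ccc2c(c1)c(cn2Cc1ccccc1)-c1c(OC)c(OC)c(-c2c[nH]c3ccc(OCc4ccccc4)cc23)c(OC)c1OC
F0 | step 9 | none | none
F3 | step 4 | (4-bromo-2,3,5,6-tetramethoxyphenyl)lithium | [Li]c1c(OC)c(OC)c(Br)c(OC)c1OC
F4 | step 4 | (4-bromo-2,3,5,6-tetramethoxyphenyl)zinc chloride | Cl[Zn]c1c(OC)c(OC)c(Br)c(OC)c1OC
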